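The 5,6-dihydropyran-2-one ring is unravelled by excising its O1–C2(=O) unit as carbon dioxide. An open-chain δ-tosyloxy β-diketone that already carries the whole dienoate side chain is carboxylated at its central carbon (ring C3, flanked by the C4 and side-chain carbonyls) as a magnesium chelate; the new carboxylate then displaces the secondary tosylate at C6 with inversion. One operation thus forms C3–C2 and O1–C6, closes the lactone and sets C6 (R) from purchased (S)-pent-4-yn-2-ol. The step exploits the 1,4-disposition of nucleophilic C3 and electrophilic C6 across the C4 ketone. The other two stereocentres come from (R)-citronellal and (S)-2-methylbutan-1-ol.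

Key step: step 9

Remark: ring atoms are numbered O1, C2 (lactone carbonyl), C3 (acyl-bearing carbon), C4 (enol carbon), C5 (CH2), C6 (CHCH3); the 3-acyl-pyran-2,4-dione is drawn throughout as the 4-hydroxy enol tautomer, and its other tautomers are treated as the same compound.
Remark: carbon dioxide is counted as a starting material (20) because it supplies the lactone carboxyl.

Step 1
Reactants: 1 (S)-2-methylbutan-1-ol; 2 tert-butyl 2-(triphenyl-λ5-phosphanylidene)acetate
Product: 5 tert-butyl (2Z,4S)-2-bromo-4-methylhex-2-enoate, via (S)-2-methylbutanal 3 (not isolated), via bromo ylide 4 (not isolated)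
Conditions: 1, TEMPO (10 mol %), PhI(OAc)2, CH2Cl2, rt; separately 2, NBS, CH2Cl2, −20 °C; solutions combined, −20 °C to rt
Reagents that add atoms: N-bromosuccinimide, O=C1CCC(=O)N1Br
Why: Oxoammonium (TEMPO) oxidation should give the aldehyde without epimerisation, and Wittig olefination with the α-bromo ylide made in the flask by NBS bromination of the stabilised ylide should give mainly the (Z)-2-bromo enoate (alkyl cis to Br), the stereocentre being carried over from 1.

Step 2
Reactants: 6 (R)-citronellal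
Product: 7 (4R)-4,8-dimethylnon-7-en-1-yne
Conditions: dimethyl (1-diazo-2-oxopropyl)phosphonate, K2CO3, MeOH, 0 °C to rt
Reagents that add atoms: dimethyl (1-diazo-2-oxopropyl)phosphonate, CC(=O)C(=[N+]=[N-])P(=O)(OC)OC
Why: Seyferth–Gilbert homologation (Ohira–Bestmann variant) converts the aldehyde into the terminal alkyne under mild carbonate conditions that leave the β-stereocentre untouched.

Step 3
Reactants: 7 (4R)-4,8-dimethylnon-7-en-1-yne; 5 tert-butyl (2Z,4S)-2-bromo-4-methylhex-2-enoate
Product: 10 tert-butyl (2E,3E,6R)-6,10-dimethyl-2-[(2S)-2-methylbutylidene]undeca-3,9-dienoate, via alkenylzirconocene chloride 8 (not isolated), via alkenylzinc chloride 9 (not isolated)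
Conditions: Cp2Zr(H)Cl, THF, rt; then ZnCl2, THF, 0 °C; then 5, Pd(PPh3)4 (5 mol %), rt
Reagents that add atoms: none
Why: Syn hydrozirconation of the terminal alkyne (the trisubstituted alkene is inert) gives the (E)-alkenyl metal, and Negishi coupling after transmetalation to zinc proceeds with retention at both sp2 carbons, so the (2E,3E)-diene follows from the geometries of 5 and 8.

Step 4
Reactants: 10 tert-butyl (2E,3E,6R)-6,10-dimethyl-2-[(2S)-2-methylbutylidene]undeca-3,9-dienoate
Product: 12 tert-butyl (2E,3E,6R)-6-methyl-2-[(2S)-2-methylbutylidene]-9-oxonon-3-enoate, via epoxide 11 (not isolated)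
Conditions: mCPBA (1.0 equiv), NaHCO3, CH2Cl2, 0 °C; then H5IO6, THF/H2O, 0 °C to rt
Reagents that add atoms: 3-chloroperbenzoic acid, OOC(=O)c1cccc(Cl)c1
Why: Prilezhaev epoxidation should select the electron-rich trisubstituted alkene over the electron-poor dienoate, and periodic acid cleaves the epoxide (Malaprade-type glycol cleavage) to the aldehyde and acetone.

Step 5
Reactants: 13 (S)-pent-4-yn-2-ol
Product: 14 (S)-pent-4-yn-2-yl 4-methylbenzenesulfonate
Conditions: TsCl, pyridine, 0 °C to rt
Reagents that add atoms: 4-methylbenzenesulfonyl chloride, Cc1ccc(cc1)S(Cl)(=O)=O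
Why: O-Sulfonylation of the secondary alcohol occurs at oxygen with retention at carbon and installs the leaving group on the purchased stereocentre.

Step 6
Reactants: 14 (S)-pent-4-yn-2-yl 4-methylbenzenesulfonate; 12 tert-butyl (2E,3E,6R)-6-methyl-2-[(2S)-2-methylbutylidene]-9-oxonon-3-enoate
Product: 16 tert-butyl (2E,3E,6R,13S)-9-hydroxy-6-methyl-2-[(2S)-2-methylbutylidene]-13-(tosyloxy)tetradec-3-en-10-ynoate, via lithium acetylide 15 (not isolated)
Conditions: 14, n-BuLi, THF, −78 °C; then 12, −78 °C; then H2O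
Reagents that add atoms: none
Why: Deprotonation of the terminal alkyne at −78 °C should outrun attack on the sulfonate, and 1,2-addition of the lithium acetylide to the aldehyde gives the propargylic alcohol as a mixture of C9 epimers that the next step removes.

Step 7
Reactants: 16 tert-butyl (2E,3E,6R,13S)-9-hydroxy-6-methyl-2-[(2S)-2-methylbutylidene]-13-(tosyloxy)tetradec-3-en-10-ynoate
Product: 17 tert-butyl (2E,3E,6R,13S)-6-methyl-2-[(2S)-2-methylbutylidene]-9-oxo-13-(tosyloxy)tetradec-3-en-10-ynoate
Conditions: Dess–Martin periodinane, NaHCO3, CH2Cl2, 0 °C to rt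
Reagents that add atoms: none
Why: Dess–Martin oxidation converts the propargylic alcohol into the ynone under buffered, non-basic conditions that spare the tosylate and the dienoate.

Step 8
Reactants: 17 tert-butyl (2E,3E,6R,13S)-6-methyl-2-[(2S)-2-methylbutylidene]-9-oxo-13-(tosyloxy)tetradec-3-en-10-ynoate
Product: 19 tert-butyl (2E,3E,6R,13S)-6-methyl-2-[(2S)-2-methylbutylidene]-9,11-dioxo-13-(tosyloxy)tetradec-3-enoate, via diethylamino enone 18 (not isolated)
Conditions: Et2NH (1.2 equiv), EtOH, 0 °C to rt; then 1 M aq. HCl, THF, rt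
Reagents that add atoms: water, O
Why: Aza-Michael addition of the secondary amine to the ynone followed by mild acid hydrolysis of the enaminone amounts to a regioselective hydration to the 1,3-diketone, under conditions that a secondary tosylate and a tert-butyl ester should survive.

Step 9
Reactants: 19 tert-butyl (2E,3E,6R,13S)-6-methyl-2-[(2S)-2-methylbutylidene]-9,11-dioxo-13-(tosyloxy)tetradec-3-enoate; 20 carbon dioxide
Product: 22 tert-butyl (2E,3E,6R)-9-[(6R)-4-hydroxy-6-methyl-2-oxo-5,6-dihydro-2H-pyran-3-yl]-6-methyl-2-[(2S)-2-methylbutylidene]-9-oxonon-3-enoate, via magnesium-bound carboxylate 21 (not isolated)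
Conditions: Mg(OTf)2 (2 equiv), i-Pr2NEt (3 equiv), CO2 (10 bar), MeCN, 25 to 50 °C; then aq. citric acid
Reagents that add atoms: none
Why: Proposed new method: soft enolisation gives the U-shaped magnesium diketonate, whose central carbon adds reversibly to CO2 to give the magnesium-bound 2-acyl-3-oxo carboxylate 21, and this carboxylate, held by the chelate beside C5–C6, displaces the tosylate irreversibly, which drains the unfavourable carboxylation equilibrium. The closest known reactions are the magnesium-mediated carboxylation of ketone enolates with CO2 and the silver-catalysed carboxylation–cyclisation of alkynyl ketones, joined here to a carboxylate SN2 lactonisation. The pyranone ring closes by 6-exo-tet attack of carboxylate oxygen on C6. The only new stereocentre, C6, is set by inversion of the purchased (S)-tosylate to (R). The step needs C-carboxylation over O-carboxylation and lactonisation over enolate O-alkylation or E1cB loss of tosylate: O-carboxylation is reversible and cannot close a six-membered ring, the chelate holds the diketonate oxygens away from C6, the enolate form makes the C5 hydrogens non-acidic, and the triflate counter-ion and hindered amine exclude a double-inversion pathway.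

Step 10
Reactants: 22 tert-butyl (2E,3E,6R)-9-[(6R)-4-hydroxy-6-methyl-2-oxo-5,6-dihydro-2H-pyran-3-yl]-6-methyl-2-[(2S)-2-methylbutylidene]-9-oxonon-3-enoate
Product: 23 (2E,3E,6R)-9-[(6R)-4-hydroxy-6-methyl-2-oxo-5,6-dihydro-2H-pyran-3-yl]-6-methyl-2-[(2S)-2-methylbutylidene]-9-oxonon-3-enoic acid (CNP0281879.1)
Conditions: TFA/CH2Cl2 (1:4), 0 °C to rt
Reagents that add atoms: none
Why: Acidolysis of the tert-butyl ester (E1 loss of 2-methylpropene) frees the dienoic acid, and the acyl-dihydropyranone, the diene and the stereocentres should be stable to TFA.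

Compound list
1 | (S)-2-methylbutan-1-ol | CC[C@H](C)CO | starting material
2 | tert-butyl 2-(triphenyl-λ5-phosphanylidene)acetate | CC(C)(C)OC(=O)C=P(c1ccccc1)(c1ccccc1)c1ccccc1 | starting material
3 | (S)-2-methylbutanal | CC[C@H](C)C=O | intermediate
4 | tert-butyl 2-bromo-2-(triphenyl-λ5-phosphanylidene)acetate | CC(C)(C)OC(=O)C(Br)=P(c1ccccc1)(c1ccccc1)c1ccccc1 | intermediate
5 | tert-butyl (2Z,4S)-2-bromo-4-methylhex-2-enoate | CC[C@H](C)/C=C(\Br)C(=O)OC(C)(C)C | intermediate
6 | (R)-citronellal, (3R)-3,7-dimethyloct-6-enal | O=CC[C@H](C)CCC=C(C)C | starting material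
7 | (4R)-4,8-dimethylnon-7-en-1-yne | C#CC[C@H](C)CCC=C(C)C | intermediate
8 | chlorobis(cyclopentadienyl)[(1E,4R)-4,8-dimethylnona-1,7-dien-1-yl]zirconium | Cl[Zr](/C=C/C[C@H](C)CCC=C(C)C)(C1C=CC=C1)C1C=CC=C1 | intermediate
9 | chloro[(1E,4R)-4,8-dimethylnona-1,7-dien-1-yl]zinc | Cl[Zn]/C=C/C[C@H](C)CCC=C(C)C | intermediate
10 | tert-butyl (2E,3E,6R)-6,10-dimethyl-2-[(2S)-2-methylbutylidene]undeca-3,9-dienoate | CC[C@H](C)/C=C(\C=C\C[C@H](C)CCC=C(C)C)C(=O)OC(C)(C)C | intermediate
11 | tert-butyl (2E,3E,6R)-8-(3,3-dimethyloxiran-2-yl)-6-methyl-2-[(2S)-2-methylbutylidene]oct-3-enoate (both epoxide epimers) | CC[C@H](C)/C=C(\C=C\C[C@H](C)CCC1OC1(C)C)C(=O)OC(C)(C)C | intermediate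
12 | tert-butyl (2E,3E,6R)-6-methyl-2-[(2S)-2-methylbutylidene]-9-oxonon-3-enoate | CC[C@H](C)/C=C(\C=C\C[C@H](C)CCC=O)C(=O)OC(C)(C)C | intermediate
13 | (S)-pent-4-yn-2-ol | C#CC[C@H](C)O | starting material
14 | (S)-pent-4-yn-2-yl 4-methylbenzenesulfonate | C#CC[C@H](C)OS(=O)(=O)c1ccc(C)cc1 | intermediate
15 | lithium acetylide of 14, [(4S)-4-(tosyloxy)pent-1-yn-1-yl]lithium | [Li]C#CC[C@H](C)OS(=O)(=O)c1ccc(C)cc1 | intermediate
16 | tert-butyl (2E,3E,6R,13S)-9-hydroxy-6-methyl-2-[(2S)-2-methylbutylidene]-13-(tosyloxy)tetradec-3-en-10-ynoate (both C9 epimers) | CC[C@H](C)/C=C(\C=C\C[C@H](C)CCC(O)C#CC[C@H](C)OS(=O)(=O)c1ccc(C)cc1)C(=O)OC(C)(C)C | intermediate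
17 | tert-butyl (2E,3E,6R,13S)-6-methyl-2-[(2S)-2-methylbutylidene]-9-oxo-13-(tosyloxy)tetradec-3-en-10-ynoate | CC[C@H](C)/C=C(\C=C\C[C@H](C)CCC(=O)C#CC[C@H](C)OS(=O)(=O)c1ccc(C)cc1)C(=O)OC(C)(C)C | intermediate
18 | tert-butyl (2E,3E,6R,13S)-11-(diethylamino)-6-methyl-2-[(2S)-2-methylbutylidene]-9-oxo-13-(tosyloxy)tetradeca-3,10-dienoate | CC[C@H](C)/C=C(\C=C\C[C@H](C)CCC(=O)C=C(C[C@H](C)OS(=O)(=O)c1ccc(C)cc1)N(CC)CC)C(=O)OC(C)(C)C | intermediate
19 | tert-butyl (2E,3E,6R,13S)-6-methyl-2-[(2S)-2-methylbutylidene]-9,11-dioxo-13-(tosyloxy)tetradec-3-enoate | CC[C@H](C)/C=C(\C=C\C[C@H](C)CCC(=O)CC(=O)C[C@H](C)OS(=O)(=O)c1ccc(C)cc1)C(=O)OC(C)(C)C | intermediate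
20 | carbon dioxide | O=C=O | starting material
21 | tert-butyl (2E,3E,6R,13S)-10-carboxy-6-methyl-2-[(2S)-2-methylbutylidene]-9,11-dioxo-13-(tosyloxy)tetradec-3-enoate, present as its magnesium chelate (drawn as the free acid) | CC[C@H](C)/C=C(\C=C\C[C@H](C)CCC(=O)C(C(=O)O)C(=O)C[C@H](C)OS(=O)(=O)c1ccc(C)cc1)C(=O)OC(C)(C)C | intermediate
22 | tert-butyl (2E,3E,6R)-9-[(6R)-4-hydroxy-6-methyl-2-oxo-5,6-dihydro-2H-pyran-3-yl]-6-methyl-2-[(2S)-2-methylbutylidene]-9-oxonon-3-enoate | CC[C@H](C)/C=C(\C=C\C[C@H](C)CCC(=O)C1=C(O)C[C@@H](C)OC1=O)C(=O)OC(C)(C)C | intermediate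
23 | (2E,3E,6R)-9-[(6R)-4-hydroxy-6-methyl-2-oxo-5,6-dihydro-2H-pyran-3-yl]-6-methyl-2-[(2S)-2-methylbutylidene]-9-oxonon-3-enoic acid (CNP0281879.1) | CC[C@H](C)/C=C(\C=C\C[C@H](C)CCC(=O)C1=C(O)C[C@@H](C)OC1=O)C(=O)O | target

Total step count: 10.
Longest linear sequence: 8 steps (steps 2, 3, 4, 6, 7, 8, 9 and 10 from (R)-citronellal; the branch from 1 through step 1 is equally long).

Steps most likely to fail

Step 9 (Proposed new method). The carboxylation equilibrium of the magnesium diketonate may lie too far on the side of free CO2. Slower background processes could then consume the precursor or erode the configuration at C6: O-alkylation of the enolate to a 2,3-dihydropyran-4-one, or E1cB loss of tosylate followed by non-stereospecific ring closure. The fallback uses known chemistry, sets out from 12 and comes back at 22; the ring is made first and the acyl bond last. Chlorite oxidation of 12 (NaClO2, NaH2PO4, 2-methylbut-2-ene, t-BuOH/H2O) should give (4R,6E,8E,10S)-8-(tert-butoxycarbonyl)-4,10-dimethyldodeca-6,8-dienoic acid F1. In parallel, purchased ethyl (R)-3-hydroxybutanoate is condensed with excess lithium enolate of tert-butyl acetate (LDA, THF, −78 to −20 °C) to tert-butyl (5R)-5-hydroxy-3-oxohexanoate F2. TFA in CH2Cl2 lactonises this to (6R)-4-hydroxy-6-methyl-5,6-dihydro-2H-pyran-2-one F3. DCC and DMAP in CH2Cl2 then join F1 and F3 by O-acylation and DMAP-mediated O-to-C acyl shift to give 22.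

Step 6. The organolithium may attack the sulfonate at sulfur, the base may eliminate the homopropargylic tosylate, or the acetylide may enolise the aldehyde instead of adding to it. The fallback sets out from 12 and 14 and comes back at 17, with no organolithium and no separate oxidation. Aldehyde 12 is oxidised with NaClO2 as above to (4R,6E,8E,10S)-8-(tert-butoxycarbonyl)-4,10-dimethyldodeca-6,8-dienoic acid F4. This is converted under neutral conditions with 1-chloro-N,N,2-trimethylprop-1-en-1-amine (CH2Cl2, 0 °C) into tert-butyl (2E,3E,6R)-9-chloro-6-methyl-2-[(2S)-2-methylbutylidene]-9-oxonon-3-enoate F5. Acyl Sonogashira coupling of F5 with 14 (PdCl2(PPh3)2, CuI, Et3N, THF, rt) should give ynone 17 directly.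

Step 1. The weakly nucleophilic bromo ylide may olefinate slowly, which would allow the α-stereocentre of the aldehyde to epimerise and the Z/E selectivity to fall short. The fallback sets out from 1 and 2 and comes back at 5; the halogen is introduced after the olefination by addition and elimination. Alcohol 1 is oxidised as in step 1 to 3 and olefinated with the unbrominated, more reactive ylide 2 (CH2Cl2, rt) to tert-butyl (2E,4S)-4-methylhex-2-enoate F6. Br2 in CH2Cl2 at 0 °C adds to give tert-butyl (4S)-2,3-dibromo-4-methylhexanoate F7. Et3N in CH2Cl2 then eliminates HBr to the thermodynamically preferred (Z)-2-bromo enoate 5.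

Further compounds
F1 | step 9 | (4R,6E,8E,10S)-8-(tert-butoxycarbonyl)-4,10-dimethyldodeca-6,8-dienoic acid | CC[C@H](C)/C=C(\C=C\C[C@H](C)CCC(=O)O)C(=O)OC(C)(C)C
F2 | step 9 | tert-butyl (5R)-5-hydroxy-3-oxohexanoate | C[C@@H](O)CC(=O)CC(=O)OC(C)(C)C
F3 | step 9 | (6R)-4-hydroxy-6-methyl-5,6-dihydro-2H-pyran-2-one | C[C@@H]1CC(O)=CC(=O)O1
F4 | step 6 | (4R,6E,8E,10S)-8-(tert-butoxycarbonyl)-4,10-dimethyldodeca-6,8-dienoic acid | CC[C@H](C)/C=C(\C=C\C[C@H](C)CCC(=O)O)C(=O)OC(C)(C)C
F5 | step 6 | tert-butyl (2E,3E,6R)-9-chloro-6-methyl-2-[(2S)-2-methylbutylidene]-9-oxonon-3-enoate | CC[C@H](C)/C=C(\C=C\C[C@H](C)CCC(=O)Cl)C(=O)OC(C)(C)C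
F6 | step 1 | tert-butyl (2E,4S)-4-methylhex-2-enoate | CC[C@H](C)/C=C/C(=O)OC(C)(C)C
F7 | step 1 | tert-butyl (4S)-2,3-dibromo-4-methylhexanoate | CC[C@H](C)C(Br)C(Br)C(=O)OC(C)(C)C
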